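- I had a closed, stirred, isothermal vessel charged with starting complex and incoming ligand, and I wanted to know what it held at the end of the run.

    crystals ⇌ leaving ligand, rate k1*(cs1 - [leaving ligand]) while solid is left; crystals form when [leaving ligand] > cs1 (cs1 = 7.3 mM, k1 = 0.44 s⁻¹)
    complex with two exchanged + incoming ligand → over-reaction product (k2 = 0.25 L mol⁻¹ s⁻¹)
    starting complex + incoming ligand → leaving ligand + complex with one exchanged (k3 = 0.45 L mol⁻¹ s⁻¹)
    complex with one exchanged → side product (k4 = 0.015 s⁻¹)
    complex with one exchanged + incoming ligand → leaving ligand + complex with two exchanged (k5 = 0.20 L mol⁻¹ s⁻¹)

starting complex 0.20 M; incoming ligand 0.100 M; time 12 min

* at 12 min, what has stopped the reaction, if anything has (forward and back rates have come level / it is still moving / all of the starting complex has reacted / the incoming ligand has run out first)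
* share of the starting complex used up at 12 min
* complex with two exchanged at 12 min, in percent of the starting complex charged
* side product at 12 min, in percent of the starting complex charged

- for leaving ligand the crystals are counted in
- as a solid, counted per litre of solution: crystals
- the reaction counts as stopped when no species that holds the starting complex changes by six tenths of a point or more over the second half of the time
- run time (flask): 12 min

- Each exchange step carries [incoming ligand] as a factor in its rate, so I followed that one concentration.
- At the charges, the first exchange had a half-life of 0.26 min, short against 12 min, so I expected the 0.100 M of incoming ligand, the limiting reagent against 0.20 M of starting complex, to be consumed well inside the run.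
- The bench rule is one ligand per exchange, so I put the share of starting complex used up at the ligand ceiling, the charged [incoming ligand] over the charged [starting complex], which was 50.0 %.
- The rule stops working where the second exchange competes for ligand. That competition is the ratio of k5[complex with one exchanged] to k3[starting complex].
- For the ceiling reached and no drain, I put the end value of this ratio at 0.444. It climbs from nothing, so I took its mean as 0.222, which put the share used up near 40.9 %.
- The drain to side product had a half-life of 0.77 min, not much longer than the 0.58 min of the second exchange at charged ligand, so I read my figure as low.
- The forecast's answer was: the incoming ligand has run out first, with a share used up of 44.5 % (43.5 % to 45.5 %), complex with two exchanged at 4.5 % and side product at 39.5 % of the starting complex charged. Its grounds were that “nothing reverses and the crystals only take up leaving ligand”. My figure lay below its range.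
- The simulation's answer was: the incoming ligand has run out first, with 0 % of it left at 12.0 min; the share used up was 44.6 %, with complex with two exchanged at 4.27 % and side product at 39.7 % of the starting complex charged, so this flask stopped under its ceiling of 50.0 %. In the neighbouring flask, with 0.80 M of starting complex, the ceiling fell to 12.5 %. I put the end ratio there at 0.0635, so the same reckoning gave 12.1 %. That neighbouring flask used up 12.2 % of its starting complex and ended with complex with two exchanged at 0.328 % of the starting complex charged.

All constants are made up; the rest is arithmetic.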